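Remark on the chemistry: a check of the configurations shows that the annulation product needed for the (2R,3R) target is the (2R,3R,4S) isomer (2,3-trans, 3,4-cis), which is what is drawn for 15, so the skeletons of 11 and 15 need no correction; 4-(tert-butyldimethylsilyloxy)benzaldehyde is taken as a purchasable material.

## Structural features

The target is a dihydroflavonol: a chroman-4-one in which the benzene ring A is fused to the oxygen heterocycle ring C (O1, C2, C3, C4, C4a, C8a), with a 4-hydroxyphenyl group (ring B) on C2, a hydroxyl on C3 and the ketone at C4. C2 and C3 are adjacent stereocentres, both R, with the aryl group and the C3 hydroxyl trans. C3 lies alpha to the ketone and C2 is a benzylic ether carbon para to a phenol, so base can erase either centre, by enolisation or by ring opening through a quinone methide. Ring A is a phloroglucinol unit with oxygens at C5, C7 and C8a (O1); C6 carries a 2-methylbut-3-en-2-yl group whose quaternary carbon is wedged between the oxygenated carbons C5 and C7. This side chain excludes hydrogenolysis and is sensitive to strong acid (addition of an ortho phenol to the vinyl group, loss of the tertiary allyl cation), and the free polyphenol is sensitive to air and base, so phenol protection and a mild, non-basic last step are needed. The real difficulty is twofold: the absolute configuration at C2 together with the trans relation to C3, and the placement of the quaternary carbon at C6 and not at C8. The key step exploits two features. O1 is para to C6, so ring A can be brought in as a phenol with a mirror plane through O1 and C6 whose two ortho carbons (either can become C4a) are identical and activated by three oxygens. C3 and C4 both carry oxygen, which is the pattern a cyclic cis-enediol ether leaves behind when its two alkene carbons are joined to C2 and C4a.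

## Logic of the disconnections

18 from 17. The three phenolic O–H bonds are traced back to three O–Si bonds. The free phenols would not survive the cationic and oxidative steps, and one kind of protecting group allows a single final operation. The skeleton is unchanged, but every earlier problem is moved to a stable, lipophilic compound. The forward step must be neither basic nor strongly acidic, to spare C2, C3 and the side chain.

17 from 16. No skeletal bond is cut; the C4 carbonyl is taken back to a secondary alcohol. The reason is that an oxygen at the alcohol level is what the annulation can place on C4. The gain is that the ketone, which makes C3 epimerisable and deactivates ring A, is absent from all earlier steps. The demand is an oxidant that distinguishes the benzylic C4 hydroxyl from the C3 hydroxyl.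

16 from 15. The O–H bonds on C3 and C4 are replaced by two C–O bonds to one isopropylidene carbon. A cis-diol tied into a five-membered ring is the form in which an enediol can act as a nucleophilic alkene. The demand is a hydrolysis that tolerates a benzylic C4–O bond that ionises easily; since C4 becomes a carbonyl, its configuration need not be kept.

15 into 11 and 14. C2–C3 and C4–C4a are cut. These two bonds hold ring C together, and cutting them removes the ring and all three stereocentres at once and leaves two pieces. Because 11 has a symmetric ring A, the bond to ring A can form at either ortho carbon with the same result. The forward step needs facial control at a cation that has no directing group, exo topology, and an acid mild enough for the silyl ethers and the side chain.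

11 into 7 and 9, by way of 10. The aryl O–C bond of the mixed acetal (the future O1–C2) is cut. This separates ring A from ring B at a heteroatom bond and gives two simple aromatic compounds. The forward step must form this bond under basic conditions, because an acid-catalysed acetal exchange would send the cation on to the nucleophilic carbons of ring A.

9 from 8. The two acetal C–O bonds are cut back to the aldehyde carbonyl; 8 is purchased. The demand is only that the aryl silyl ether survives catalytic acid.

14 from 13, and 13 from 12. The ring C=C bond is traced to C–H and C–Cl, and the C–Cl bond to C–H. This reaches a cheap cyclic ketal. The demand is a chlorination alpha to oxygen and an elimination that does not turn into substitution.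

7 from 6, and 6 from 5. Only O–Si bonds change: the free hydroxyl of 5, which is ortho to the side chain, is silylated, and the silyl ether para to the side chain is then removed. This moves the free oxygen from an ortho to the para position and creates the mirror plane. The demand is steric discrimination between the one unhindered and the two hindered silyl ethers.

5 from 4. The bond between ring A and the quaternary carbon is cut and the allyl unit is reconnected through its other terminus to oxygen (retro-Claisen). The quaternary carbon and its position between two oxygens then follow from a sigmatropic shift, with no alkylation at carbon. The demand is a clean ortho rearrangement; the two ortho positions of 4 are equivalent.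

4 into 2 and 3. The O–CH2 bond is cut, leaving a phenol and an allylic bromide. The demand is O- rather than C-alkylation.

2 from 1. Two O–Si bonds are cut. The demand is an acceptable statistical bis-silylation of a triol with threefold symmetry.

## Other disconnections considered

Alternative 1: The cut lies inside the side chain, at the bonds from the quaternary carbon to one methyl and to the vinyl group. The quaternary carbon is thereby traced to the carbonyl carbon of A2 (tert-butyl 2-acetyl-3-(methoxymethoxy)-5-(triisopropylsilyloxy)phenyl carbonate).
- Forward key step: CH3MgBr would add to the ketone, the tertiary alkoxide would take over the tert-butoxycarbonyl group from the neighbouring oxygen and leave as carbonate to give an ortho-quinone methide, and vinylmagnesium bromide would add to the exocyclic carbon. The product would be A1 (3-(methoxymethoxy)-2-(2-methylbut-3-en-2-yl)-5-(triisopropylsilyloxy)phenol).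
- In its favour: the three ring A oxygens of A1 are chemically distinct, so the oxygen para to the side chain can be unmasked by fluoride without steric discrimination between like groups. On this point it is better than the chosen plan, whose step 5 depends on such discrimination. The quaternary carbon is made in one flask.
- Against: the quinone methide carries two methyl groups on its exocyclic carbon and can tautomerise by a 1,5-hydrogen shift to an isopropenyl phenol before a second Grignard reagent adds to that crowded carbon. A2 needs a regioselective acylation and three different protecting groups on phloroglucinol. The sequence does nothing for ring C or the stereocentres, so it would replace only steps 1 to 5.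
- Comparison: on structure, both plans place the quaternary carbon between two oxygens with certainty. On mechanism, the Claisen shift of the chosen plan is intramolecular and needs no organometallic reagent, whereas the cascade depends on an intermolecular addition to a hindered, isomerisable intermediate. On step economy the two are about equal up to the ring A phenol; the alternative is ahead in oxygen differentiation and behind in reliability.

Alternative 2: The cut goes through ring C at O1–C2 and C3–C4. It gives the salicyl alcohol A4 (2-(hydroxymethyl)-3,5-bis(methoxymethoxy)-4-(2-methylbut-3-en-2-yl)phenol) and the enol ester A5 ((E)-2-[4-(methoxymethoxy)phenyl]ethenyl acetate).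
- Forward key step: a chiral phosphoric acid would dehydrate A4 to the ortho-quinone methide, and [4+2] addition of A5 across O1 and C4 would give A3 ((2R,3S)-5,7-bis(methoxymethoxy)-2-[4-(methoxymethoxy)phenyl]-6-(2-methylbut-3-en-2-yl)chroman-3-yl acetate). The trans relation would follow from the (E) alkene.
- In its favour: enantioselective cycloadditions of ortho-quinone methides under chiral phosphoric acids are an established reaction class, whereas the enantioselective form of the chosen key step is not. On this point the alternative is the better one. It uses the same symmetric ring A, so on regiochemistry the two are equal.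
- Against: C4 arrives as CH2, so the ketone needs a benzylic C–H oxidation (in practice two steps) on an electron-rich flavan next to C3; the chosen plan brings C4 in already oxygenated. A quinone methide with an unsubstituted exocyclic CH2 is hard to generate with a phosphoric acid and oligomerises readily. An enol acetate is a much weaker nucleophile than an enediol ether. Removal of the methoxymethyl groups at the end needs acid while phenols sit ortho to the allyl group.
- Comparison: structurally both close ring C on the same phenol. Mechanistically the alternative has the better precedent for enantiocontrol but the weaker partners. In step count the lead-up is similar and the endgame is longer (acetate cleavage, two oxidation steps, deprotection, against three steps here).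

Alternative 3: Here ring A is disconnected, at C8a–C8, C7–C8, C5–C6 and C4a–C5. This leads back to the diazoketone A7 ((2R,3R)-3-(tert-butyldimethylsilyloxy)-2-[4-(tert-butyldimethylsilyloxy)phenyl]-6-(2-diazoacetyl)-2,3-dihydro-4H-pyran-4-one), which already holds ring C and both stereocentres, and the siloxyalkyne A8 (triisopropyl[(3,3-dimethylpent-4-en-1-yn-1-yl)oxy]silane).
- Forward key step: irradiation would trigger a Wolff rearrangement to a vinylketene, followed by [2+2] addition of A8, four-electron ring opening, six-electron ring closure and tautomerisation. The product would be A6 ((2R,3R)-3-(tert-butyldimethylsilyloxy)-2-[4-(tert-butyldimethylsilyloxy)phenyl]-5-hydroxy-6-(2-methylbut-3-en-2-yl)-7-(triisopropylsilyloxy)chroman-4-one).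
- In its favour: the substitution pattern of ring A is dictated by the mechanism (hydroxyl from the ketene carbon at C5, the alkyne substituent at C6, the silyloxy group at C7), with no C6/C8 question. The C4 ketone is present throughout, so only desilylation follows. On regiochemical certainty and on the length of the endgame this alternative is better than the chosen plan.
- Against: C2 and C3 must be made beforehand in enantiopure A7, a separate asymmetric synthesis of a 2,3-dihydropyran-4-one of some eight or more steps. They must then survive light and heat next to a ketone and beta to an enol ether oxygen (epimerisation at C3, beta-elimination of O1). A8 has a quaternary carbon beside the alkyne, which slows the [2+2] step, and a vinyl group that can react with the ketene. The enone of A7 has its own photochemistry.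
- Comparison: structurally both plans are convergent. Mechanistically the alternative is a known pericyclic cascade where the chosen step needs new catalyst control, but it exposes existing stereocentres to harsh conditions where the chosen step creates them late and at low temperature. In step count the chosen plan is shorter overall.

Key step: step 10

## Route

Step 1
Reactants: 1 phloroglucinol (benzene-1,3,5-triol)
Product: 2 3,5-bis(tert-butyldimethylsilyloxy)phenol
Conditions: TBSCl (2.0 equiv), imidazole, DMF, 0 °C → rt; mono- and tris-silyl ethers separated and recycled
Reagents that add atoms: tert-butyldimethylsilyl chloride (TBSCl), CC(C)(C)[Si](C)(C)Cl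
Why: Statistical O-silylation of a triol with threefold symmetry; with two equivalents the bis-ether should be the main product, and the under- and over-silylated material can be returned to the same reaction after resilylation or partial methanolysis.

Step 2
Reactants: 2 3,5-bis(tert-butyldimethylsilyloxy)phenol; 3 1-bromo-3-methylbut-2-ene
Product: 4 1,3-bis(tert-butyldimethylsilyloxy)-5-(3-methylbut-2-enyloxy)benzene
Conditions: K2CO3, acetone, rt
Reagents that add atoms: none
Why: Williamson ether synthesis; K2CO3 in acetone favours O- over C-alkylation of the phenoxide and at room temperature should leave the aryl silyl ethers intact.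

Step 3
Reactants: 4 1,3-bis(tert-butyldimethylsilyloxy)-5-(3-methylbut-2-enyloxy)benzene
Product: 5 3,5-bis(tert-butyldimethylsilyloxy)-2-(2-methylbut-3-en-2-yl)phenol
Conditions: PhNEt2, 170 °C
Reagents that add atoms: none
Why: Aromatic Claisen rearrangement ([3,3]-sigmatropic shift): the allyl terminus that bears the two methyl groups bonds to an ortho carbon, so the O-bound 3-methylbut-2-enyl group becomes the C-bound 2-methylbut-3-en-2-yl group with its quaternary carbon. The two ortho positions of 4 are equivalent, and the dienone should enolise to the phenol before a second shift to the hindered para position can take place.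

Step 4
Reactants: 5 3,5-bis(tert-butyldimethylsilyloxy)-2-(2-methylbut-3-en-2-yl)phenol
Product: 6 1,3,5-tris(tert-butyldimethylsilyloxy)-2-(2-methylbut-3-en-2-yl)benzene
Conditions: TBSOTf, 2,6-lutidine, CH2Cl2, 0 °C → rt
Reagents that add atoms: tert-butyldimethylsilyl trifluoromethanesulfonate (TBSOTf), CC(C)(C)[Si](C)(C)OS(=O)(=O)C(F)(F)F
Why: Silylation of a hindered phenol with a silyl triflate and a non-nucleophilic base; the triflate is chosen because the hydroxyl is flanked by the quaternary carbon.

Step 5
Reactants: 6 1,3,5-tris(tert-butyldimethylsilyloxy)-2-(2-methylbut-3-en-2-yl)benzene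
Product: 7 3,5-bis(tert-butyldimethylsilyloxy)-4-(2-methylbut-3-en-2-yl)phenol
Conditions: K2CO3 (0.5 equiv), MeOH–THF, 0 °C, stopped at mono-cleavage
Reagents that add atoms: none
Why: Base-promoted methanolysis of an aryl silyl ether, selective on steric grounds: the silyloxy group para to the side chain is flanked by two hydrogens, while the other two are shielded by the quaternary carbon, so methoxide should reach only the para silicon. This unmasks the oxygen that becomes O1 and leaves a phenol with a mirror plane.

Step 6
Reactants: 8 4-(tert-butyldimethylsilyloxy)benzaldehyde
Product: 9 tert-butyl[4-(dimethoxymethyl)phenoxy]dimethylsilane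
Conditions: HC(OMe)3, MeOH, PPTS (cat.), rt; then Et3N
Reagents that add atoms: trimethyl orthoformate, COC(OC)OC; methanol, CO
Why: Acid-catalysed acetalisation driven by the orthoformate as water scavenger; the aryl silyl ether tolerates catalytic PPTS in methanol at room temperature.

Step 7
Reactants: 9 tert-butyl[4-(dimethoxymethyl)phenoxy]dimethylsilane; 7 3,5-bis(tert-butyldimethylsilyloxy)-4-(2-methylbut-3-en-2-yl)phenol
Product: 11 1-{methoxy[4-(tert-butyldimethylsilyloxy)phenyl]methoxy}-3,5-bis(tert-butyldimethylsilyloxy)-4-(2-methylbut-3-en-2-yl)benzene (racemic at the acetal carbon), via tert-butyl{4-[chloro(methoxy)methyl]phenoxy}dimethylsilane 10 (not isolated)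
Conditions: 9, AcCl (1.05 equiv), ZnBr2 (0.1 mol%), CH2Cl2, 0 °C; then 7, i-Pr2NEt, CH2Cl2, −40 °C → rt; purification on Et3N-deactivated silica
Reagents that add atoms: acetyl chloride, CC(=O)Cl (it supplies the chlorine of intermediate 10; no atom of it remains in 11)
Why: Exchange of an acetal methoxy group for chloride with an acyl chloride under zinc halide catalysis, then O-alkylation of the phenol under amine base, the same reaction type as a methoxymethyl protection. Working under basic conditions keeps the oxocarbenium ion away from the nucleophilic carbons of ring A, which an acid-catalysed acetal exchange would not.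

Step 8
Reactants: 12 2,2-dimethyl-1,3-dioxolane
Product: 13 4-chloro-2,2-dimethyl-1,3-dioxolane (racemic)
Conditions: SO2Cl2 (1.0 equiv), AIBN (cat.), neat, 65 °C, N2 sweep; distillation
Reagents that add atoms: sulfuryl chloride, O=S(=O)(Cl)Cl
Why: Free-radical chain chlorination alpha to an ether oxygen; the ketal carbon has no hydrogen, so abstraction should occur at C4 (equivalent to C5) in preference to the methyl groups.

Step 9
Reactants: 13 4-chloro-2,2-dimethyl-1,3-dioxolane
Product: 14 2,2-dimethyl-1,3-dioxole
Conditions: KOtBu, tetraglyme, 0 → 60 °C; product distilled out and kept over K2CO3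
Reagents that add atoms: none
Why: Base-induced 1,2-elimination of HCl from an alpha-chloro ether (the reaction type used to make vinylene carbonate), with a hindered alkoxide that is a poor nucleophile; the volatile enediol ether is removed from the high-boiling solvent as it forms.

Step 10
Reactants: 11 1-{methoxy[4-(tert-butyldimethylsilyloxy)phenyl]methoxy}-3,5-bis(tert-butyldimethylsilyloxy)-4-(2-methylbut-3-en-2-yl)benzene; 14 2,2-dimethyl-1,3-dioxole
Product: 15 (2R,3R,4S)-5,7-bis(tert-butyldimethylsilyloxy)-2-[4-(tert-butyldimethylsilyloxy)phenyl]-6-(2-methylbut-3-en-2-yl)chroman-3,4-diol 3,4-O-isopropylidene ketal (2,3-trans, 3,4-cis)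
Conditions: 14 (3 equiv), chiral IDPi Brønsted acid (BINOL-derived imidodiphosphorimidate with 3,3'-bis[3,5-bis(trifluoromethyl)phenyl] groups and an N-triflyl core, 5 mol%, enantiomer chosen so that the Si face of C2 stays open), 5 Å molecular sieves, toluene, −60 °C; Et3N quench
Reagents that add atoms: none
Why: Proposed new method: the chiral acid protonates the methoxy oxygen of 11, methanol leaves, and the (E)-aryl oxocarbenium ion O1=C2, stabilised by the 4-silyloxyphenyl group, stays paired with the confined chiral anion; the closest known reaction type is the racemic SnCl4-promoted oxa-Povarov annulation of aryl oxocarbenium ions from mixed aryl acetals with alkenes, and chiral-anion control of other oxocarbenium additions makes the enantioselective variant plausible. One alkene carbon of the enediol ether 14 adds to C2 (bond C2–C3) and the 1,3-dioxolan-4-ylium centre that results at C4 is captured by the ring A carbon ortho to O1 (bond C4–C4a), so the process is a stepwise cationic [4+2] whose second stage closes the six-membered ring C by a 6-exo-trig Friedel–Crafts attack on the C4=O+ bond; loss of the arenium proton regenerates the acid. C2 is set by the counter-anion, which has to cover the Re face of the cation so that 14 adds to the Si face and gives 2R. C3 is set relative to C2 by an exo approach, in which the dioxole ring points away from ring A and the anion, and this places the C3 oxygen trans to the aryl group. C4 is set by the ring fusion, because the tethered arene can reach the cation only on the face that carries C2, which makes the C3 and C4 oxygens cis. No regiochemical control is needed, since the symmetry of ring A in 11 makes the two carbons ortho to O1 identical, each lying ortho to O1 and ortho and para to a silyloxy group. Chemoselectivity rests on the much higher nucleophilicity of 14 than of the hindered monosubstituted vinyl group, on the excess of 14, and on sieves that bind the methanol set free.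

Step 11
Reactants: 15 (2R,3R,4S)-5,7-bis(tert-butyldimethylsilyloxy)-2-[4-(tert-butyldimethylsilyloxy)phenyl]-6-(2-methylbut-3-en-2-yl)chroman-3,4-diol 3,4-O-isopropylidene ketal
Product: 16 (2R,3S)-5,7-bis(tert-butyldimethylsilyloxy)-2-[4-(tert-butyldimethylsilyloxy)phenyl]-6-(2-methylbut-3-en-2-yl)chroman-3,4-diol (2,3-trans; mixture of C4 epimers; the change of the C3 descriptor from R to S is a priority change only)
Conditions: AcOH–THF–H2O (3:1:1), 30 °C
Reagents that add atoms: water, O
Why: Acid-catalysed hydrolysis of an isopropylidene ketal; the benzylic C4–O bond should ionise readily because of the three ring A oxygens and water captures the cation, and either C4 epimer is acceptable because C4 becomes a carbonyl. Aryl silyl ethers, C2 and C3 should be untouched by dilute acetic acid.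

Step 12
Reactants: 16 (2R,3S)-5,7-bis(tert-butyldimethylsilyloxy)-2-[4-(tert-butyldimethylsilyloxy)phenyl]-6-(2-methylbut-3-en-2-yl)chroman-3,4-diol
Product: 17 (2R,3R)-5,7-bis(tert-butyldimethylsilyloxy)-3-hydroxy-2-[4-(tert-butyldimethylsilyloxy)phenyl]-6-(2-methylbut-3-en-2-yl)chroman-4-one (2,3-trans)
Conditions: DDQ (1.2 equiv), 1,4-dioxane, rt
Reagents that add atoms: none
Why: Chemoselective oxidation of an electron-rich benzylic alcohol by DDQ (hydride abstraction assisted by ring A), which should leave the non-benzylic C3 hydroxyl alone and does not cleave the glycol. Once the ketone is formed ring A is deactivated and further oxidation should stop; C2 and C3 are not involved.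

Step 13
Reactants: 17 (2R,3R)-5,7-bis(tert-butyldimethylsilyloxy)-3-hydroxy-2-[4-(tert-butyldimethylsilyloxy)phenyl]-6-(2-methylbut-3-en-2-yl)chroman-4-one
Product: 18 (2R,3R)-3,5,7-trihydroxy-2-(4-hydroxyphenyl)-6-(2-methylbut-3-en-2-yl)chroman-4-one (target CNP0527000.1)
Conditions: TBAF (3.5 equiv), AcOH (3.5 equiv), THF, 0 °C → rt
Reagents that add atoms: none
Why: Fluoride cleavage of aryl silyl ethers; buffering with acetic acid keeps phenoxide out of solution, so that neither enolisation at C3 nor ring opening at C2 through a quinone methide should scramble the stereocentres, and the acid is too weak to add to the vinyl group.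

## Compound list

1 | phloroglucinol (benzene-1,3,5-triol) | Oc1cc(O)cc(O)c1 | starting material
2 | 3,5-bis(tert-butyldimethylsilyloxy)phenol | Oc1cc(O[Si](C)(C)C(C)(C)C)cc(O[Si](C)(C)C(C)(C)C)c1 | intermediate
3 | 1-bromo-3-methylbut-2-ene | CC(C)=CCBr | starting material
4 | 1,3-bis(tert-butyldimethylsilyloxy)-5-(3-methylbut-2-enyloxy)benzene | CC(C)=CCOc1cc(O[Si](C)(C)C(C)(C)C)cc(O[Si](C)(C)C(C)(C)C)c1 | intermediate
5 | 3,5-bis(tert-butyldimethylsilyloxy)-2-(2-methylbut-3-en-2-yl)phenol | C=CC(C)(C)c1c(O)cc(O[Si](C)(C)C(C)(C)C)cc1O[Si](C)(C)C(C)(C)C | intermediate
6 | 1,3,5-tris(tert-butyldimethylsilyloxy)-2-(2-methylbut-3-en-2-yl)benzene | C=CC(C)(C)c1c(O[Si](C)(C)C(C)(C)C)cc(O[Si](C)(C)C(C)(C)C)cc1O[Si](C)(C)C(C)(C)C | intermediate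
7 | 3,5-bis(tert-butyldimethylsilyloxy)-4-(2-methylbut-3-en-2-yl)phenol | C=CC(C)(C)c1c(O[Si](C)(C)C(C)(C)C)cc(O)cc1O[Si](C)(C)C(C)(C)C | intermediate
8 | 4-(tert-butyldimethylsilyloxy)benzaldehyde | O=Cc1ccc(O[Si](C)(C)C(C)(C)C)cc1 | starting material
9 | tert-butyl[4-(dimethoxymethyl)phenoxy]dimethylsilane | COC(OC)c1ccc(O[Si](C)(C)C(C)(C)C)cc1 | intermediate
10 | tert-butyl{4-[chloro(methoxy)methyl]phenoxy}dimethylsilane (racemic, not isolated) | COC(Cl)c1ccc(O[Si](C)(C)C(C)(C)C)cc1 | intermediate
11 | 1-{methoxy[4-(tert-butyldimethylsilyloxy)phenyl]methoxy}-3,5-bis(tert-butyldimethylsilyloxy)-4-(2-methylbut-3-en-2-yl)benzene (racemic at the acetal carbon) | C=CC(C)(C)c1c(O[Si](C)(C)C(C)(C)C)cc(OC(OC)c2ccc(O[Si](C)(C)C(C)(C)C)cc2)cc1O[Si](C)(C)C(C)(C)C | intermediate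
12 | 2,2-dimethyl-1,3-dioxolane | CC1(C)OCCO1 | starting material
13 | 4-chloro-2,2-dimethyl-1,3-dioxolane (racemic) | CC1(C)OCC(Cl)O1 | intermediate
14 | 2,2-dimethyl-1,3-dioxole | CC1(C)OC=CO1 | intermediate
15 | (2R,3R,4S)-5,7-bis(tert-butyldimethylsilyloxy)-2-[4-(tert-butyldimethylsilyloxy)phenyl]-6-(2-methylbut-3-en-2-yl)chroman-3,4-diol 3,4-O-isopropylidene ketal (2,3-trans, 3,4-cis) | C=CC(C)(C)c1c(O[Si](C)(C)C(C)(C)C)cc2c(c1O[Si](C)(C)C(C)(C)C)[C@@H]3OC(C)(C)O[C@@H]3[C@@H](c4ccc(O[Si](C)(C)C(C)(C)C)cc4)O2 | intermediate
16 | (2R,3S)-5,7-bis(tert-butyldimethylsilyloxy)-2-[4-(tert-butyldimethylsilyloxy)phenyl]-6-(2-methylbut-3-en-2-yl)chroman-3,4-diol (2,3-trans; mixture of C4 epimers) | C=CC(C)(C)c1c(O[Si](C)(C)C(C)(C)C)cc2c(c1O[Si](C)(C)C(C)(C)C)C(O)[C@H](O)[C@@H](c1ccc(O[Si](C)(C)C(C)(C)C)cc1)O2 | intermediate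
17 | (2R,3R)-5,7-bis(tert-butyldimethylsilyloxy)-3-hydroxy-2-[4-(tert-butyldimethylsilyloxy)phenyl]-6-(2-methylbut-3-en-2-yl)chroman-4-one | C=CC(C)(C)c1c(O[Si](C)(C)C(C)(C)C)cc2c(c1O[Si](C)(C)C(C)(C)C)C(=O)[C@H](O)[C@@H](c1ccc(O[Si](C)(C)C(C)(C)C)cc1)O2 | intermediate
18 | (2R,3R)-3,5,7-trihydroxy-2-(4-hydroxyphenyl)-6-(2-methylbut-3-en-2-yl)chroman-4-one | C=CC(C)(C)c1c(O)cc2c(c1O)C(=O)[C@H](O)[C@@H](c1ccc(O)cc1)O2 | target

## Step count and least certain steps

Total step count: 13. Longest linear sequence: 10 steps (steps 1 to 5, 7 and 10 to 13); steps 6, 8 and 9 lie on side branches.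

**Step 10 (key step).**
- What may go wrong: insufficient discrimination between the two faces of C2 inside the ion pair, since the cation offers the anion no hydrogen-bonding handle. Approach in the endo sense would give the 2,3-cis diastereomer, which would have to be separated. The acid and the released methanol may consume 14, and the benzylic carbon may migrate from O1 to a ring A carbon.
- Fallback by known chemistry, setting out from 11 (with 14) and returning at 15: the annulation is run without a chiral element, with SnCl4 in CH2Cl2 at −78 °C, the established racemic Lewis-acid oxa-Povarov reaction. It should give 15 as a racemate, that is together with its mirror image (2S,3S,4R)-5,7-bis(tert-butyldimethylsilyloxy)-2-[4-(tert-butyldimethylsilyloxy)phenyl]-6-(2-methylbut-3-en-2-yl)chroman-3,4-diol 3,4-O-isopropylidene ketal F1. The two are separated by preparative chromatography on a chiral stationary phase (amylose tris(3,5-dimethylphenylcarbamate), supercritical CO2 with 2-propanol), and the route continues from 15.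

**Step 7.**
- What may go wrong: C-alkylation of ring A instead of O-alkylation, because the chloro ether 10 ionises very easily and the ring carbons of 7 are strong nucleophiles. The mixed acetal may also hydrolyse during isolation.
- Fallback, setting out from 9 and 7 and returning at 11: 9 is treated with Et3SiOTf and 2,4,6-collidine in CH2Cl2 at 0 °C. This converts it into the non-acidic pyridinium salt 1-{methoxy[4-(tert-butyldimethylsilyloxy)phenyl]methyl}-2,4,6-trimethylpyridinium trifluoromethanesulfonate F2, a tamed oxocarbenium equivalent of the kind used to make mixed acetals from alcohols. 7 and a further equivalent of collidine are then added, and the phenol oxygen displaces collidine to give 11.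

**Step 5.**
- What may go wrong: loss of more than one silyl group, or transfer of silyl groups between phenoxides, so that the para oxygen is not the only one set free.
- Fallback, setting out from 5 and returning at 7, which replaces selective cleavage by selective acylation:
  - 5 is fully desilylated with TBAF in THF at 0 °C to 2-(2-methylbut-3-en-2-yl)benzene-1,3,5-triol F3.
  - Pivaloyl chloride (1.0 equiv) and pyridine in CH2Cl2 at −40 °C should acylate only the unhindered hydroxyl para to the side chain, giving 3,5-dihydroxy-4-(2-methylbut-3-en-2-yl)phenyl 2,2-dimethylpropanoate F4.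
  - TBSOTf and 2,6-lutidine silylate the two hindered hydroxyls to 3,5-bis(tert-butyldimethylsilyloxy)-4-(2-methylbut-3-en-2-yl)phenyl 2,2-dimethylpropanoate F5.
  - i-Bu2AlH in CH2Cl2 at −78 °C removes the ester reductively and gives 7.

**Step 11.**
- What may go wrong: the C4 cation formed under acid may react further before water captures it, by a 1,2-hydride shift from C3 to give a 3-ketone or by arylation of a second molecule at C8.
- Fallback, setting out from 15 and returning at 17, which avoids acid and the diol altogether (no new compound, F0): DDQ in CH2Cl2 with pH 7 buffer at 0 °C → rt should abstract hydride from C4 of the ketal. Water adds to the cyclic oxocarbenium ion, and the resulting hemiketal collapses to the C4 ketone and loses acetone from the C3 oxygen.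

**Step 12.**
- What may go wrong: slow hydride abstraction, because in the preferred half-chair the C4–H bond lies close to the plane of ring A and overlaps poorly with it. Oxidation at the C2–H bond may compete, and the acidic hydroquinone formed may ionise C4.
- Fallback, setting out from 16 and returning at 18, which replaces chemoselective oxidation by protection:
  - Et3SiCl and imidazole in DMF at −20 °C should silylate the C3 hydroxyl, the more accessible one since the C4 hydroxyl is shielded by the neighbouring C5 silyloxy group. The product is (2R,3S)-5,7-bis(tert-butyldimethylsilyloxy)-2-[4-(tert-butyldimethylsilyloxy)phenyl]-6-(2-methylbut-3-en-2-yl)-3-(triethylsilyloxy)chroman-4-ol F6 (C4 epimers).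
  - Dess–Martin periodinane with NaHCO3 in CH2Cl2 oxidises the remaining alcohol to (2R,3R)-5,7-bis(tert-butyldimethylsilyloxy)-2-[4-(tert-butyldimethylsilyloxy)phenyl]-6-(2-methylbut-3-en-2-yl)-3-(triethylsilyloxy)chroman-4-one F7.
  - TBAF buffered with AcOH in THF removes all four silyl groups and gives 18.

## Further compounds

F1 | step 10 | (2S,3S,4R)-5,7-bis(tert-butyldimethylsilyloxy)-2-[4-(tert-butyldimethylsilyloxy)phenyl]-6-(2-methylbut-3-en-2-yl)chroman-3,4-diol 3,4-O-isopropylidene ketal (enantiomer of 15) | C=CC(C)(C)c1c(O[Si](C)(C)C(C)(C)C)cc2c(c1O[Si](C)(C)C(C)(C)C)[C@H]3OC(C)(C)O[C@H]3[C@H](c4ccc(O[Si](C)(C)C(C)(C)C)cc4)O2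
F2 | step 7 | 1-{methoxy[4-(tert-butyldimethylsilyloxy)phenyl]methyl}-2,4,6-trimethylpyridinium trifluoromethanesulfonate (racemic) | COC(c1ccc(O[Si](C)(C)C(C)(C)C)cc1)[n+]1c(C)cc(C)cc1C.[O-]S(=O)(=O)C(F)(F)F
F3 | step 5 | 2-(2-methylbut-3-en-2-yl)benzene-1,3,5-triol | C=CC(C)(C)c1c(O)cc(O)cc1O
F4 | step 5 | 3,5-dihydroxy-4-(2-methylbut-3-en-2-yl)phenyl 2,2-dimethylpropanoate | C=CC(C)(C)c1c(O)cc(OC(=O)C(C)(C)C)cc1O
F5 | step 5 | 3,5-bis(tert-butyldimethylsilyloxy)-4-(2-methylbut-3-en-2-yl)phenyl 2,2-dimethylpropanoate | C=CC(C)(C)c1c(O[Si](C)(C)C(C)(C)C)cc(OC(=O)C(C)(C)C)cc1O[Si](C)(C)C(C)(C)C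
F0 | step 11 | none | none
F6 | step 12 | (2R,3S)-5,7-bis(tert-butyldimethylsilyloxy)-2-[4-(tert-butyldimethylsilyloxy)phenyl]-6-(2-methylbut-3-en-2-yl)-3-(triethylsilyloxy)chroman-4-ol (mixture of C4 epimers) | C=CC(C)(C)c1c(O[Si](C)(C)C(C)(C)C)cc2c(c1O[Si](C)(C)C(C)(C)C)C(O)[C@H](O[Si](CC)(CC)CC)[C@@H](c1ccc(O[Si](C)(C)C(C)(C)C)cc1)O2
F7 | step 12 | (2R,3R)-5,7-bis(tert-butyldimethylsilyloxy)-2-[4-(tert-butyldimethylsilyloxy)phenyl]-6-(2-methylbut-3-en-2-yl)-3-(triethylsilyloxy)chroman-4-one | C=CC(C)(C)c1c(O[Si](C)(C)C(C)(C)C)cc2c(c1O[Si](C)(C)C(C)(C)C)C(=O)[C@H](O[Si](CC)(CC)CC)[C@@H](c1ccc(O[Si](C)(C)C(C)(C)C)cc1)O2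
A1 | alternative 1 | 3-(methoxymethoxy)-2-(2-methylbut-3-en-2-yl)-5-(triisopropylsilyloxy)phenol | C=CC(C)(C)c1c(O)cc(O[Si](C(C)C)(C(C)C)C(C)C)cc1OCOC
A2 | alternative 1 | tert-butyl 2-acetyl-3-(methoxymethoxy)-5-(triisopropylsilyloxy)phenyl carbonate | CC(=O)c1c(OC(=O)OC(C)(C)C)cc(O[Si](C(C)C)(C(C)C)C(C)C)cc1OCOC
A3 | alternative 2 | (2R,3S)-5,7-bis(methoxymethoxy)-2-[4-(methoxymethoxy)phenyl]-6-(2-methylbut-3-en-2-yl)chroman-3-yl acetate | C=CC(C)(C)c1c(OCOC)cc2c(c1OCOC)C[C@H](OC(C)=O)[C@@H](c1ccc(OCOC)cc1)O2
A4 | alternative 2 | 2-(hydroxymethyl)-3,5-bis(methoxymethoxy)-4-(2-methylbut-3-en-2-yl)phenol | C=CC(C)(C)c1c(OCOC)cc(O)c(CO)c1OCOC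
A5 | alternative 2 | (E)-2-[4-(methoxymethoxy)phenyl]ethenyl acetate | CC(=O)O/C=C/c1ccc(OCOC)cc1
A6 | alternative 3 | (2R,3R)-3-(tert-butyldimethylsilyloxy)-2-[4-(tert-butyldimethylsilyloxy)phenyl]-5-hydroxy-6-(2-methylbut-3-en-2-yl)-7-(triisopropylsilyloxy)chroman-4-one | C=CC(C)(C)c1c(O[Si](C(C)C)(C(C)C)C(C)C)cc2c(c1O)C(=O)[C@H](O[Si](C)(C)C(C)(C)C)[C@@H](c1ccc(O[Si](C)(C)C(C)(C)C)cc1)O2
A7 | alternative 3 | (2R,3R)-3-(tert-butyldimethylsilyloxy)-2-[4-(tert-butyldimethylsilyloxy)phenyl]-6-(2-diazoacetyl)-2,3-dihydro-4H-pyran-4-one | [N-]=[N+]=CC(=O)C1=CC(=O)[C@H](O[Si](C)(C)C(C)(C)C)[C@@H](c2ccc(O[Si](C)(C)C(C)(C)C)cc2)O1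
A8 | alternative 3 | triisopropyl[(3,3-dimethylpent-4-en-1-yn-1-yl)oxy]silane | C=CC(C)(C)C#CO[Si](C(C)C)(C(C)C)C(C)C
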